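## Structural features

The target is a fully substituted furan-2(5H)-one (O1, C2(=O), C3, C4, C5) with three bromoaryl arms. C3 bears the secondary carbinol C7 with ring A (3,5-dibromo-4-methoxyphenyl), C4 bears ring B (3-bromo-4-hydroxyphenyl) directly, and C5 is joined through the exocyclic C5=C6 double bond to ring C (3-bromo-4-hydroxyphenyl). C7 (S) is the only stereocentre and has no stereogenic neighbour; the only other stereo-element is the Z geometry of C5=C6 (ring C syn to O1). C7 is benzylic and allylic to C3=C4, and a cation there would be delocalised through C4 towards the para oxygen of ring B, so the carbinol is sensitive to acid (ionisation, racemisation) and to oxidation. The enol lactone O1–C5=C6 is open to ring opening by alkoxide or hydroxide and to Z/E isomerisation. The five aryl C–Br bonds exclude zerovalent palladium or zerovalent nickel coupling, halogen–lithium exchange and hydrogenolysis. The real difficulty is to build the tetrasubstituted C3=C4 alkene with its three different arms in a defined order while C7 stays enantiopure and no aryl bromide is touched. The key step uses two facts: C2(=O)–C3=C4, with the C7 arm on C3 and ring B on C4, is a ring-opened cyclopropenone, and O1–C5 (with C6 and ring C attached) is the carbonyl group of an arylacetaldehyde.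

## Logic of the disconnections

20 ⇒ 19. The O–Si bond at C7 and the two aryl O–CH2 acetal bonds are cut. The phenols and the carbinol have to be masked through organozinc, carbene, ylide and enolate chemistry. Nothing is gained in skeleton, but every later intermediate becomes non-acidic and non-nucleophilic. The forward step must be one acid treatment mild enough not to ionise C7 or open the enol lactone.

19 ⇒ 16. No skeletal bond is cut; the C5=C6 unsaturation is removed so that C5 is sp3 and carries hydrogen. This is the oxidation level that an aldehyde carbon reaches when it becomes C5 of the ring, and it takes the Z olefin out of the ring-forming step. The forward step must functionalise C5 selectively (through 17 and 18) and eliminate towards C6 to the Z isomer, which is also the more stable one.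

16 ⇒ 10 + 14. C4–C5 and O1–C2 are cut. This splits the molecule into two halves of similar size and makes the ring by one C–C and one C–O bond under nucleophilic catalysis, with no metal near the aryl bromides. The C3=C4 alkene and the placement of the C7 arm and ring B are inherited from 10. The forward step requires attack of the catalyst at C4 and not C3, and carbonyl addition to 14 faster than its enolisation.

10 ⇒ 7 + 8. The two bonds from the carbonyl carbon C2 to C3 and C4 are cut; C2 is a carbene carbon delivered as CF2 (through 9) and unmasked by hydrolysis. This reduces the strained ring to an alkyne. The carbene must add to a hindered alkyne without harm to the silyl ether, the acetal or C7.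

7 ⇒ 6 ⇒ 4 + 5. The O–Si bond is cut, then the bond between C7 and the alkyne carbon. This is the only stereogenic bond formation of the route and falls on two achiral, simple partners. It demands enantioface control in the alkynyl transfer to 5 (Re face) and a silyl group bulky enough to shield C3 later.

4 ⇒ 2 + 3 ⇒ 1. The terminal alkyne carbon is cut back to an aldehyde (one-carbon homologation with 3), and the acetal is cut back to the phenol. The homologation must avoid organolithium reagents, which would exchange the aryl bromide.

14 ⇒ 13 ⇒ 12 ⇒ 11. Only oxidation level and protection change: the aldehyde comes from the primary alcohol, the acetal from the phenol, and the alcohol from the arylacetic acid. 14 is labile and is therefore made last and used at once.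

## Other disconnections considered

Alternative 1: The cut runs through C2–C3 and C4–C5. O1, C2, C5 and C6 with ring C come from 2-[3-bromo-4-(methoxymethoxy)benzyl]-5-ethoxy-4-methyloxazole A2; C3, C4 and C7 come from the ynone A1 (ring A aroyl, ring B on the alkyne).
- Forward key step: A2 and A1 combine in a thermal [4+2] cycloaddition across the oxazole C2 and C5 positions. The bridged adduct loses acetonitrile by retro-[4+2] to give the 2-ethoxyfuran A3.
- In its favour: no metal and no strained or enolisable partner; two C–C bonds and the whole heterocycle in one convergent step; the orientation is polarity-matched (the ethoxy-bearing terminus bonds to the carbon next to the ketone); A1 needs no asymmetric catalysis.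
- Against it here: A3 has C7 as a ketone. The stereocentre would be made late by enantioselective reduction of a ketone flanked by two flat sp2 groups on an electrophilic 3-acylbutenolide, where conjugate reduction competes. The ethoxyfuran must be hydrolysed, C5–C6 must still be oxidised as in the chosen route, and a hindered diaryl ynone is likely to need high temperature.
- Comparison: on regiochemical security the alternative is the better plan, since step 9 depends on a kinetic choice between two alkene carbons. On absence of metals at the ring-forming step the two are equal. The chosen plan is better on C7 (fixed in step 3 on a simple aldehyde and only carried afterwards) and on operations after ring formation (two from 16, about four from A3).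

Alternative 2: The cut is the C3=C4 double bond. O1–C2 is already present in the enol ester A4, the ring A aroylacetate of the Z enol of a ring B/ring C 1,2-dione.
- Forward key step: an intramolecular Knoevenagel condensation. The active methylene (C3) adds to the ring B ketone (C4) in a 5-exo-trig aldol closure, and dehydration gives the keto butenolide A5 with the Z ylidene carried in from A4.
- In its favour: ring and ylidene arrive together, so no C5 oxidation sequence is needed; no silyl group is needed at C7; the closure is an ordinary enolate–ketone condensation; no metal is used.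
- Against it here: A4 is an enol ester of a β-keto acid, an activated acyl donor. The base needed for the condensation can fragment it or cause acyl shifts, and its preparation needs site- and Z-selective O-acylation of one of two possible enols. A5 again has C7 as a ketone, with the same late reduction problem, now on a cross-conjugated ylidene lactone.
- Comparison: on oxidation-level economy at C5/C6 the alternative is better, and on paper it is shorter. On absence of metals the two are equal. The chosen plan is better on stereocontrol and rests on more stable precursors (10 is stable, 14 is freshly made), at the price of protecting-group and C5 adjustment steps.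

Alternative 3: The cut is O1–C5. The alkynoic acid A8 (C2 acid, C3 bearing the protected C7 carbinol, tertiary C4 alcohol with ring B, C5≡C6 alkyne to ring C) would come from aldol addition of the enolate of the β-silyloxy ester A6 to the ketone of ynone A7, then ester hydrolysis.
- Forward key step: AgNO3 activates C5≡C6, the carboxylic acid adds anti in a 5-exo-dig closure, and protodemetalation gives the Z ylidene lactone A9. Dehydration across C3–C4 would complete the butenolide.
- In its favour: the Z geometry follows directly from anti oxymetalation; C7 can be set by a well-tried enantioselective reduction of a β-keto ester; no C5 oxidation is needed; monovalent silver does not insert into aryl bromides.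
- Against it here: the enolate of A6 has the silyloxy group β to the carbanion and can eliminate. Addition to A7 may go 1,4 as well as 1,2. A8 is a tertiary benzylic propargylic β-hydroxy acid set up for retro-aldol cleavage during hydrolysis and lactonisation. The final dehydration passes through a C3 carbanion or C4 cation next to the C7 silyloxy group.
- Comparison: on the Z olefin the alternative is better (set by mechanism, not by thermodynamic preference). On tolerance of the aryl bromides it is about equal. The step count is comparable. The ring-forming mechanism is at least as well founded as that of step 9, but the precursor is more fragile than 10, and the chosen route forms C3=C4 within the annulation without a separate dehydration.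

Key step: step 9

Assumption: (R)-BINOL is taken to direct the alkynyl group to the Re face of 5 (the mirror image of the Si-face delivery usual for (S)-BINOL/Ti(OiPr)4), which gives S at C7; the other antipode of the ligand is used if Mosher ester analysis of 6 shows the opposite sense.

Step 1
Reactants: 1 3-bromo-4-hydroxybenzaldehyde
Product: 2 3-bromo-4-(methoxymethoxy)benzaldehyde
Conditions: MOMCl, iPr2NEt, CH2Cl2, 0 °C → rt
Reagents that add atoms: chloromethyl methyl ether (MOMCl), COCCl
Why: O-alkylation of the phenol by the α-chloro ether under amine base (methoxymethyl protection); the aldehyde is untouched, and the acetal adds no stereocentre and should resist the base, organozinc, carbene and ylide steps ahead.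

Step 2
Reactants: 2 3-bromo-4-(methoxymethoxy)benzaldehyde; 3 dimethyl (1-diazo-2-oxopropyl)phosphonate
Product: 4 2-bromo-4-ethynyl-1-(methoxymethoxy)benzene
Conditions: K2CO3, MeOH, 0 °C → rt
Reagents that add atoms: dimethyl (1-diazo-2-oxopropyl)phosphonate (compound 3), CC(=O)C(=[N+]=[N-])P(=O)(OC)OC
Why: Ohira–Bestmann (Seyferth–Gilbert) homologation: methanolysis of 3 gives the diazomethylphosphonate anion, Horner–Wadsworth–Emmons addition and loss of N2 give the alkylidene carbene, and a 1,2-hydride shift gives the terminal alkyne; no organolithium is used, so the aryl bromide is safe.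

Step 3
Reactants: 4 2-bromo-4-ethynyl-1-(methoxymethoxy)benzene; 5 3,5-dibromo-4-methoxybenzaldehyde
Product: 6 (S)-1-(3,5-dibromo-4-methoxyphenyl)-3-[3-bromo-4-(methoxymethoxy)phenyl]prop-2-yn-1-ol
Conditions: ZnEt2, toluene, reflux; then (R)-BINOL (20 mol %), Ti(OiPr)4 (50 mol %), CH2Cl2, rt; then 5, rt; aq. NH4Cl
Reagents that add atoms: none
Why: Catalytic asymmetric alkynylzinc addition to an aromatic aldehyde under BINOL/Ti(OiPr)4 catalysis: the alkynyl(ethyl)zinc made from 4 and ZnEt2 is transferred inside the chiral titanium complex to the Re face of 5, which sets C7 as S; aryl bromides and the acetal are inert to the dialkylzinc.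

Step 4
Reactants: 6 (S)-1-(3,5-dibromo-4-methoxyphenyl)-3-[3-bromo-4-(methoxymethoxy)phenyl]prop-2-yn-1-ol
Product: 7 (S)-tert-butyl{1-(3,5-dibromo-4-methoxyphenyl)-3-[3-bromo-4-(methoxymethoxy)phenyl]prop-2-yn-1-yloxy}dimethylsilane
Conditions: TBSCl, imidazole, DMF, rt
Reagents that add atoms: tert-butyldimethylsilyl chloride (TBSCl), CC(C)(C)[Si](C)(C)Cl
Why: Standard imidazole-promoted silylation of a secondary propargylic alcohol without change at C7; the silyl ether prevents O–H insertion of the carbene in step 5 and trapping of the ketene in step 9, and its bulk later shields C3.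

Step 5
Reactants: 7 (S)-tert-butyl{1-(3,5-dibromo-4-methoxyphenyl)-3-[3-bromo-4-(methoxymethoxy)phenyl]prop-2-yn-1-yloxy}dimethylsilane; 8 trimethyl(trifluoromethyl)silane
Product: 10 2-[(S)-(tert-butyldimethylsilyloxy)(3,5-dibromo-4-methoxyphenyl)methyl]-3-[3-bromo-4-(methoxymethoxy)phenyl]cycloprop-2-en-1-one, via 3,3-difluorocyclopropene 9 (not isolated)
Conditions: TMSCF3, NaI, THF, 110 °C (sealed tube); then moist SiO2, CH2Cl2, rt
Reagents that add atoms: trimethyl(trifluoromethyl)silane (compound 8), C[Si](C)(C)C(F)(F)F; water, O
Why: [2+1] cycloaddition of singlet difluorocarbene (iodide-initiated fragmentation of 8) to the electron-rich aryl alkyne gives 9, whose C–F bonds ionise to an aryl-stabilised fluorocyclopropenium ion that water converts into the cyclopropenone on moist silica; C7 takes no part and keeps its configuration.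

Step 6
Reactants: 11 (3-bromo-4-hydroxyphenyl)acetic acid
Product: 12 2-(3-bromo-4-hydroxyphenyl)ethanol
Conditions: BH3·SMe2, THF, 0 °C → rt; MeOH, then aqueous work-up
Reagents that add atoms: none
Why: Chemoselective borane reduction of the carboxylic acid (through the acyloxyborane) to the primary alcohol; the aryl bromide is not reduced and the phenol is set free again on work-up.

Step 7
Reactants: 12 2-(3-bromo-4-hydroxyphenyl)ethanol
Product: 13 2-[3-bromo-4-(methoxymethoxy)phenyl]ethanol
Conditions: MOMCl, K2CO3, acetone, 0 °C → rt
Reagents that add atoms: chloromethyl methyl ether (MOMCl), COCCl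
Why: Carbonate deprotonates only the phenol and not the aliphatic alcohol, so O-alkylation by the chloro ether should take place selectively at the phenolic oxygen.

Step 8
Reactants: 13 2-[3-bromo-4-(methoxymethoxy)phenyl]ethanol
Product: 14 [3-bromo-4-(methoxymethoxy)phenyl]acetaldehyde
Conditions: DMP, CH2Cl2, 0 °C → rt
Reagents that add atoms: none
Why: Dess–Martin oxidation of the primary alcohol stops at the aldehyde under non-aqueous, nearly neutral conditions; the enolisable arylacetaldehyde is not stored but used directly in step 9.

Step 9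
Reactants: 10 2-[(S)-(tert-butyldimethylsilyloxy)(3,5-dibromo-4-methoxyphenyl)methyl]-3-[3-bromo-4-(methoxymethoxy)phenyl]cycloprop-2-en-1-one; 14 [3-bromo-4-(methoxymethoxy)phenyl]acetaldehyde
Product: 16 3-[(S)-(tert-butyldimethylsilyloxy)(3,5-dibromo-4-methoxyphenyl)methyl]-4-[3-bromo-4-(methoxymethoxy)phenyl]-5-[3-bromo-4-(methoxymethoxy)benzyl]furan-2(5H)-one (both C5 epimers), via ketenyl phosphonium ylide 15 (not isolated)
Conditions: PMe3 (20 mol %), CH2Cl2, 0 °C → rt; 14 added slowly by syringe pump
Reagents that add atoms: none
Why: The phosphine attacks C4 of 10 (the alkene carbon carrying ring B), and relief of ring strain breaks the C2–C4 bond to leave ylide 15, a ketene at C3=C2 with the carbanion on C4 next to ring B. C4 of 15 then adds to the carbonyl carbon of 14 (C4–C5), and the new alkoxide O1 acylates itself on the ketene carbon C2 (5-exo-dig with respect to the ketene C=O), closing the O1–C2–C3–C4–C5 ring as a lactone enolate. β-Elimination of PMe3 from C4 of this enolate (E1cB) returns the catalyst and restores C3=C4. The closest known reaction type is the phosphine-catalysed (3+2) annulation of cyclopropenones with aldehydes to butenolides. C5 is the only new stereocentre; the remote C7 centre controls it only weakly, and both epimers are carried on because C5 becomes trigonal in step 10. The step needs phosphine attack at C4 and not C3, which the branched silyloxybenzyl group on C3 (steric shielding) and the aryl stabilisation of the ylide formed at C4 should secure. It also needs carbonyl addition to outrun proton transfer from the enolisable aldehyde, for which 14 is kept at low concentration and the normal preference of phosphorus ylides for carbonyl addition is relied on. C7 is never part of the reacting π system, the enolate has PMe3 as a far better leaving group than the C7 silyloxide, and no metal meets the aryl bromides.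

Step 10
Reactants: 16 3-[(S)-(tert-butyldimethylsilyloxy)(3,5-dibromo-4-methoxyphenyl)methyl]-4-[3-bromo-4-(methoxymethoxy)phenyl]-5-[3-bromo-4-(methoxymethoxy)benzyl]furan-2(5H)-one (both C5 epimers)
Product: 19 3-[(S)-(tert-butyldimethylsilyloxy)(3,5-dibromo-4-methoxyphenyl)methyl]-4-[3-bromo-4-(methoxymethoxy)phenyl]-5-{(Z)-[3-bromo-4-(methoxymethoxy)phenyl]methylidene}furan-2(5H)-one, via 2-trimethylsilyloxyfuran 17 (not isolated), via 5-bromobutenolide 18 (not isolated)
Conditions: NaN(SiMe3)2, THF, −78 °C; TMSCl; NBS, −78 °C; DBU, −78 °C → rt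
Reagents that add atoms: none
Why: Deprotonation at C5 gives the aromatic furanolate, O-silylation gives 17, and electrophilic bromine attacks its C5 terminus (vinylogous enol ether bromination) to give 18; amidine-induced dehydrobromination across C5–C6 then gives the ylidene (protoanemonin-type bromination–dehydrobromination), the Z isomer being favoured because ring C avoids the aryl group on C4. The base route avoids a silyl triflate, which could ionise the C7 silyloxy group next to the electron-rich furan.

Step 11
Reactants: 19 3-[(S)-(tert-butyldimethylsilyloxy)(3,5-dibromo-4-methoxyphenyl)methyl]-4-[3-bromo-4-(methoxymethoxy)phenyl]-5-{(Z)-[3-bromo-4-(methoxymethoxy)phenyl]methylidene}furan-2(5H)-one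
Product: 20 4-(3-bromo-4-hydroxyphenyl)-5-[(Z)-(3-bromo-4-hydroxyphenyl)methylidene]-3-[(S)-(3,5-dibromo-4-methoxyphenyl)(hydroxy)methyl]furan-2(5H)-one (CID71459453)
Conditions: HCl (3 M aq), THF, rt → 40 °C
Reagents that add atoms: none
Why: Acid-catalysed hydrolysis of the two aryl methoxymethyl acetals (through the oxocarbenium ion) and of the silyl ether in one operation; aqueous acid in a non-nucleophilic co-solvent is chosen so that C7 is not converted to an ether, and the enol lactone and Z olefin are stable to acid.

## Compound list

1 | 3-bromo-4-hydroxybenzaldehyde | O=Cc1ccc(O)c(Br)c1 | starting material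
2 | 3-bromo-4-(methoxymethoxy)benzaldehyde | O=Cc1ccc(OCOC)c(Br)c1 | intermediate
3 | dimethyl (1-diazo-2-oxopropyl)phosphonate | CC(=O)C(=[N+]=[N-])P(=O)(OC)OC | starting material
4 | 2-bromo-4-ethynyl-1-(methoxymethoxy)benzene | C#Cc1ccc(OCOC)c(Br)c1 | intermediate
5 | 3,5-dibromo-4-methoxybenzaldehyde | COc1c(Br)cc(C=O)cc1Br | starting material
6 | (S)-1-(3,5-dibromo-4-methoxyphenyl)-3-[3-bromo-4-(methoxymethoxy)phenyl]prop-2-yn-1-ol | COc1c(Br)cc([C@H](O)C#Cc2ccc(OCOC)c(Br)c2)cc1Br | intermediate
7 | (S)-tert-butyl{1-(3,5-dibromo-4-methoxyphenyl)-3-[3-bromo-4-(methoxymethoxy)phenyl]prop-2-yn-1-yloxy}dimethylsilane | COc1c(Br)cc([C@H](O[Si](C)(C)C(C)(C)C)C#Cc2ccc(OCOC)c(Br)c2)cc1Br | intermediate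
8 | trimethyl(trifluoromethyl)silane | C[Si](C)(C)C(F)(F)F | starting material
9 | 1-[(S)-(tert-butyldimethylsilyloxy)(3,5-dibromo-4-methoxyphenyl)methyl]-2-[3-bromo-4-(methoxymethoxy)phenyl]-3,3-difluorocyclopropene | COc1c(Br)cc([C@H](O[Si](C)(C)C(C)(C)C)C2=C(c3ccc(OCOC)c(Br)c3)C2(F)F)cc1Br | intermediate
10 | 2-[(S)-(tert-butyldimethylsilyloxy)(3,5-dibromo-4-methoxyphenyl)methyl]-3-[3-bromo-4-(methoxymethoxy)phenyl]cycloprop-2-en-1-one | COc1c(Br)cc([C@H](O[Si](C)(C)C(C)(C)C)C2=C(c3ccc(OCOC)c(Br)c3)C2=O)cc1Br | intermediate
11 | (3-bromo-4-hydroxyphenyl)acetic acid | O=C(O)Cc1ccc(O)c(Br)c1 | starting material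
12 | 2-(3-bromo-4-hydroxyphenyl)ethanol | OCCc1ccc(O)c(Br)c1 | intermediate
13 | 2-[3-bromo-4-(methoxymethoxy)phenyl]ethanol | OCCc1ccc(OCOC)c(Br)c1 | intermediate
14 | [3-bromo-4-(methoxymethoxy)phenyl]acetaldehyde | O=CCc1ccc(OCOC)c(Br)c1 | intermediate
15 | ketenyl trimethylphosphonium ylide: carbanion on C4 bearing ring B and PMe3, ketene at C3=C2, (S)-silyloxy(ring A)methyl group on C3 | COc1c(Br)cc([C@H](O[Si](C)(C)C(C)(C)C)C(=C=O)[C-](c2ccc(OCOC)c(Br)c2)[P+](C)(C)C)cc1Br | intermediate
16 | 3-[(S)-(tert-butyldimethylsilyloxy)(3,5-dibromo-4-methoxyphenyl)methyl]-4-[3-bromo-4-(methoxymethoxy)phenyl]-5-[3-bromo-4-(methoxymethoxy)benzyl]furan-2(5H)-one, both C5 epimers | COc1c(Br)cc([C@H](O[Si](C)(C)C(C)(C)C)C2=C(c3ccc(OCOC)c(Br)c3)C(Cc3ccc(OCOC)c(Br)c3)OC2=O)cc1Br | intermediate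
17 | {3-[(S)-(tert-butyldimethylsilyloxy)(3,5-dibromo-4-methoxyphenyl)methyl]-4-[3-bromo-4-(methoxymethoxy)phenyl]-5-[3-bromo-4-(methoxymethoxy)benzyl]furan-2-yloxy}trimethylsilane | COc1c(Br)cc([C@H](O[Si](C)(C)C(C)(C)C)c2c(O[Si](C)(C)C)oc(Cc3ccc(OCOC)c(Br)c3)c2-c2ccc(OCOC)c(Br)c2)cc1Br | intermediate
18 | 5-bromo-3-[(S)-(tert-butyldimethylsilyloxy)(3,5-dibromo-4-methoxyphenyl)methyl]-4-[3-bromo-4-(methoxymethoxy)phenyl]-5-[3-bromo-4-(methoxymethoxy)benzyl]furan-2(5H)-one, both C5 epimers | COc1c(Br)cc([C@H](O[Si](C)(C)C(C)(C)C)C2=C(c3ccc(OCOC)c(Br)c3)C(Br)(Cc3ccc(OCOC)c(Br)c3)OC2=O)cc1Br | intermediate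
19 | 3-[(S)-(tert-butyldimethylsilyloxy)(3,5-dibromo-4-methoxyphenyl)methyl]-4-[3-bromo-4-(methoxymethoxy)phenyl]-5-{(Z)-[3-bromo-4-(methoxymethoxy)phenyl]methylidene}furan-2(5H)-one | COc1c(Br)cc([C@H](O[Si](C)(C)C(C)(C)C)C2=C(c3ccc(OCOC)c(Br)c3)/C(=C/c3ccc(OCOC)c(Br)c3)OC2=O)cc1Br | intermediate
20 | 4-(3-bromo-4-hydroxyphenyl)-5-[(Z)-(3-bromo-4-hydroxyphenyl)methylidene]-3-[(S)-(3,5-dibromo-4-methoxyphenyl)(hydroxy)methyl]furan-2(5H)-one | COc1c(Br)cc([C@H](O)C2=C(c3ccc(O)c(Br)c3)/C(=C/c3ccc(O)c(Br)c3)OC2=O)cc1Br | target

## Step count and least certain steps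

Total step count: 11. Longest linear sequence: 8 steps (steps 1–5, then 9–11); the ring C branch (steps 6–8) joins at step 9.

Step 9 (key step). The most likely failure is proton transfer from the enolisable aldehyde 14 to the basic ylide 15, followed by aldol self-condensation of 14, so that C4–C5 bond formation is outrun and the ketene is consumed in acyclic acylation; partial phosphine attack at C3 would add a regioisomeric lactone. The fallback sets out from 10 and 2 and makes the C5–C6 bond afterwards. The same PMe3-catalysed annulation is run with monomeric formaldehyde, which cannot enolise, to give 3-[(S)-(tert-butyldimethylsilyloxy)(3,5-dibromo-4-methoxyphenyl)methyl]-4-[3-bromo-4-(methoxymethoxy)phenyl]furan-2(5H)-one F1. Vinylogous aldol addition of F1 to aldehyde 2 (TBSOTf, iPr2NEt, CH2Cl2) gives the 5-(α-silyloxybenzyl)butenolide F2, and DBU-induced β-elimination of silanol from F2 gives the Z ylidene. The fallback returns to the route at 19.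

Step 10. The most likely failure is loss of site control in the bromination: attack at C3 of 17, or at the ring positions ortho to the acetal oxygens, instead of C5. Incomplete Z selectivity in the elimination is a second possibility. The fallback sets out from 16 and uses oxygen in place of bromine. 17 is formed as before and oxidised with dimethyldioxirane (acetone, −78 °C) to 3-[(S)-(tert-butyldimethylsilyloxy)(3,5-dibromo-4-methoxyphenyl)methyl]-4-[3-bromo-4-(methoxymethoxy)phenyl]-5-[3-bromo-4-(methoxymethoxy)benzyl]-5-hydroxyfuran-2(5H)-one F3. Dehydration of F3 (MsCl, Et3N, CH2Cl2, 0 °C) towards C6 gives the ylidene. The fallback returns at 19.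

Step 11. The most likely failure is acid-promoted ionisation at C7, which would erode optical purity or cause substitution; slow cleavage of the hindered silyl ether would prolong the acid exposure. The fallback sets out from 19 and removes the groups in two stages without strong Brønsted acid. TMSOTf/2,2′-bipyridyl (CH2Cl2, 0 °C), then water, cleaves the two aryl acetals while C7 stays silylated, giving 4-(3-bromo-4-hydroxyphenyl)-5-[(Z)-(3-bromo-4-hydroxyphenyl)methylidene]-3-[(S)-(tert-butyldimethylsilyloxy)(3,5-dibromo-4-methoxyphenyl)methyl]furan-2(5H)-one F4. HF·pyridine (THF, 0 °C → rt) then removes the silyl group from F4. The fallback returns at 20.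

Step 3. The most likely failure is insufficient or inverted enantioface selection for this aldehyde–alkyne pair, with ethyl transfer from ZnEt2 as a minor competing process. The fallback sets out from 4 and 5 and sets C7 by reduction instead of addition. The bromomagnesium acetylide of 4 (EtMgBr, THF) adds to 5 to give racemic 1-(3,5-dibromo-4-methoxyphenyl)-3-[3-bromo-4-(methoxymethoxy)phenyl]prop-2-yn-1-ol F5. MnO2 oxidation gives 1-(3,5-dibromo-4-methoxyphenyl)-3-[3-bromo-4-(methoxymethoxy)phenyl]prop-2-yn-1-one F6. Corey–Bakshi–Shibata reduction of F6 (oxazaborolidine antipode chosen with ring A as the large group, catecholborane, −78 °C) gives the S alcohol. The fallback returns at 6.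

## Further compounds

F1 | step 9 | 3-[(S)-(tert-butyldimethylsilyloxy)(3,5-dibromo-4-methoxyphenyl)methyl]-4-[3-bromo-4-(methoxymethoxy)phenyl]furan-2(5H)-one | COc1c(Br)cc([C@H](O[Si](C)(C)C(C)(C)C)C2=C(c3ccc(OCOC)c(Br)c3)COC2=O)cc1Br
F2 | step 9 | 5-{[3-bromo-4-(methoxymethoxy)phenyl](tert-butyldimethylsilyloxy)methyl}-3-[(S)-(tert-butyldimethylsilyloxy)(3,5-dibromo-4-methoxyphenyl)methyl]-4-[3-bromo-4-(methoxymethoxy)phenyl]furan-2(5H)-one, mixture at C5 and C6 | COc1c(Br)cc([C@H](O[Si](C)(C)C(C)(C)C)C2=C(c3ccc(OCOC)c(Br)c3)C(C(O[Si](C)(C)C(C)(C)C)c3ccc(OCOC)c(Br)c3)OC2=O)cc1Br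
F3 | step 10 | 3-[(S)-(tert-butyldimethylsilyloxy)(3,5-dibromo-4-methoxyphenyl)methyl]-4-[3-bromo-4-(methoxymethoxy)phenyl]-5-[3-bromo-4-(methoxymethoxy)benzyl]-5-hydroxyfuran-2(5H)-one, both C5 epimers | COc1c(Br)cc([C@H](O[Si](C)(C)C(C)(C)C)C2=C(c3ccc(OCOC)c(Br)c3)C(O)(Cc3ccc(OCOC)c(Br)c3)OC2=O)cc1Br
F4 | step 11 | 4-(3-bromo-4-hydroxyphenyl)-5-[(Z)-(3-bromo-4-hydroxyphenyl)methylidene]-3-[(S)-(tert-butyldimethylsilyloxy)(3,5-dibromo-4-methoxyphenyl)methyl]furan-2(5H)-one | COc1c(Br)cc([C@H](O[Si](C)(C)C(C)(C)C)C2=C(c3ccc(O)c(Br)c3)/C(=C/c3ccc(O)c(Br)c3)OC2=O)cc1Br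
F5 | step 3 | racemic 1-(3,5-dibromo-4-methoxyphenyl)-3-[3-bromo-4-(methoxymethoxy)phenyl]prop-2-yn-1-ol | COc1c(Br)cc(C(O)C#Cc2ccc(OCOC)c(Br)c2)cc1Br
F6 | step 3 | 1-(3,5-dibromo-4-methoxyphenyl)-3-[3-bromo-4-(methoxymethoxy)phenyl]prop-2-yn-1-one | COc1c(Br)cc(C(=O)C#Cc2ccc(OCOC)c(Br)c2)cc1Br
A1 | alternative 1 | 1-(3,5-dibromo-4-methoxyphenyl)-3-[3-bromo-4-(methoxymethoxy)phenyl]prop-2-yn-1-one | COc1c(Br)cc(C(=O)C#Cc2ccc(OCOC)c(Br)c2)cc1Br
A2 | alternative 1 | 2-[3-bromo-4-(methoxymethoxy)benzyl]-5-ethoxy-4-methyloxazole | CCOc1oc(Cc2ccc(OCOC)c(Br)c2)nc1C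
A3 | alternative 1 | (3,5-dibromo-4-methoxyphenyl){5-[3-bromo-4-(methoxymethoxy)benzyl]-4-[3-bromo-4-(methoxymethoxy)phenyl]-2-ethoxyfuran-3-yl}methanone | CCOc1oc(Cc2ccc(OCOC)c(Br)c2)c(-c2ccc(OCOC)c(Br)c2)c1C(=O)c1cc(Br)c(OC)c(Br)c1
A4 | alternative 2 | (Z)-1,3-bis[3-bromo-4-(methoxymethoxy)phenyl]-3-oxoprop-1-en-2-yl 3-(3,5-dibromo-4-methoxyphenyl)-3-oxopropanoate | COc1c(Br)cc(C(=O)CC(=O)O/C(=C\c2ccc(OCOC)c(Br)c2)C(=O)c2ccc(OCOC)c(Br)c2)cc1Br
A5 | alternative 2 | 3-(3,5-dibromo-4-methoxybenzoyl)-4-[3-bromo-4-(methoxymethoxy)phenyl]-5-{(Z)-[3-bromo-4-(methoxymethoxy)phenyl]methylidene}furan-2(5H)-one | COc1c(Br)cc(C(=O)C2=C(c3ccc(OCOC)c(Br)c3)/C(=C/c3ccc(OCOC)c(Br)c3)OC2=O)cc1Br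
A6 | alternative 3 | methyl (R)-3-(tert-butyldimethylsilyloxy)-3-(3,5-dibromo-4-methoxyphenyl)propanoate (same spatial arrangement at C7 as the target) | COc1c(Br)cc([C@H](O[Si](C)(C)C(C)(C)C)CC(=O)OC)cc1Br
A7 | alternative 3 | 1,3-bis[3-bromo-4-(methoxymethoxy)phenyl]prop-2-yn-1-one | O=C(C#Cc1ccc(OCOC)c(Br)c1)c1ccc(OCOC)c(Br)c1
A8 | alternative 3 | 3-hydroxy-3,5-bis[3-bromo-4-(methoxymethoxy)phenyl]-2-[(tert-butyldimethylsilyloxy)(3,5-dibromo-4-methoxyphenyl)methyl]pent-4-ynoic acid, C7 as in the target, C3 and C4 mixed | COc1c(Br)cc([C@H](O[Si](C)(C)C(C)(C)C)C(C(=O)O)C(O)(C#Cc2ccc(OCOC)c(Br)c2)c2ccc(OCOC)c(Br)c2)cc1Br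
A9 | alternative 3 | 4-hydroxy-4-[3-bromo-4-(methoxymethoxy)phenyl]-5-{(Z)-[3-bromo-4-(methoxymethoxy)phenyl]methylidene}-3-[(tert-butyldimethylsilyloxy)(3,5-dibromo-4-methoxyphenyl)methyl]dihydrofuran-2(3H)-one, C7 as in the target, C3 and C4 mixed | COc1c(Br)cc([C@H](O[Si](C)(C)C(C)(C)C)C2C(O)(c3ccc(OCOC)c(Br)c3)/C(=C/c3ccc(OCOC)c(Br)c3)OC2=O)cc1Br
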